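**Retrosynthetic overview**
1. Target 10 ⇒ aniline 7: all three C–Br bonds of ring A are cut at once. The NH2 group directs two brominations (to its para and ortho carbons, which are also ortho and para to OMe) and is then itself replaced by Br (Sandmeyer).
2. 7 ⇒ unprotected 2-amino-6-methoxyphenol 5 + a 2-bromophenyl cation equivalent (diaryliodonium salt 4). The C–O coupling is metal-free, so no aryl bromide is at risk and no pre-brominated phenol is needed.
3. 4 ⇒ 1-bromo-2-iodobenzene 1 + 1,3,5-trimethoxybenzene 2.
4. No ring is built: both benzene rings are bought. Order of events: ring B is activated, ring A and ring B are joined through oxygen, ring A is halogenated last.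

Assumption: the target SMILES has no stereocentre and the diaryl ether axis rotates freely, so the compound is achiral and no stereocontrol is required.

**Step 1**
Reactants: 1 1-bromo-2-iodobenzene; 2 1,3,5-trimethoxybenzene
Product: 4 (2-bromophenyl)(2,4,6-trimethoxyphenyl)iodonium 4-methylbenzenesulfonate, via Koser-type iodane 3 (not isolated)
Conditions: mCPBA (1.05 equiv), TsOH·H2O (1.0 equiv), MeCN, 77 °C, 30 min; then 2 (1.0 equiv), 77 °C, 10 min; Et2O trituration
Reagents that add atoms: p-toluenesulfonic acid monohydrate, Cc1ccc(cc1)S(=O)(=O)O.O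
Why: One-pot diaryliodonium salt synthesis, in which the aryl iodide is oxidised to a hydroxy(tosyloxy)iodoarene of trivalent iodine that then undergoes electrophilic aromatic substitution on the very electron-rich arene 2, leaving trimethoxyphenyl as a non-transferable dummy ligand.

**Step 2**
Reactants: 5 2-amino-6-methoxyphenol; 4 (2-bromophenyl)(2,4,6-trimethoxyphenyl)iodonium 4-methylbenzenesulfonate
Product: 7 2-(2-bromophenoxy)-3-methoxyaniline, via potassium phenolate 6 (not isolated)
Conditions: KOtBu (1.05 equiv), degassed THF, 0 °C, 15 min, N2; then 4 (1.15 equiv), rt to 45 °C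
Reagents that add atoms: none
Why: Metal-free O-arylation of a phenoxide with a diaryliodonium salt (ligand exchange at trivalent iodine, then ligand coupling), in which the anionic oxygen reacts at room temperature while the neutral NH2 does not, the electron-poorer ortho-substituted 2-bromophenyl group is transferred in preference to trimethoxyphenyl, and the absence of any transition metal leaves the C–Br bond untouched.

**Step 3**
Reactants: 7 2-(2-bromophenoxy)-3-methoxyaniline
Product: 10 1,2,5-tribromo-3-(2-bromophenoxy)-4-methoxybenzene, via dibromoaniline 8 (not isolated), via arenediazonium bromide 9 (not isolated)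
Conditions: NBS (2.05 equiv), MeCN, 0 °C to rt, dark; then cannulate into CuBr2 (1.5 equiv), t-BuONO (1.5 equiv), MeCN, 60 °C
Reagents that add atoms: N-bromosuccinimide, BrN1C(=O)CCC1=O; CuBr2, Br[Cu]Br
Why: Electrophilic aromatic bromination goes para and ortho to NH2 (sites that OMe activates as well, so the aniline ring reacts far faster than ring B and the carbon para to the ether oxygen stays C–H), and a non-aqueous Sandmeyer bromodediazoniation (alkyl nitrite with CuBr2) then converts the directing NH2 into the third bromine, the excess of divalent copper bromide trapping the aryl radical before Pschorr cyclisation onto ring B.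

**Compound list**
1 | 1-bromo-2-iodobenzene | Brc1ccccc1I | starting material
2 | 1,3,5-trimethoxybenzene | COc1cc(OC)cc(OC)c1 | starting material
3 | 1-bromo-2-[hydroxy(tosyloxy)iodo]benzene (Koser-type iodane) | Cc1ccc(cc1)S(=O)(=O)OI(O)c1ccccc1Br | intermediate
4 | (2-bromophenyl)(2,4,6-trimethoxyphenyl)iodonium 4-methylbenzenesulfonate | COc1cc(OC)c([I+]c2ccccc2Br)c(OC)c1.Cc1ccc(cc1)S(=O)(=O)[O-] | intermediate
5 | 2-amino-6-methoxyphenol | COc1cccc(N)c1O | starting material
6 | potassium 2-amino-6-methoxyphenolate | COc1cccc(N)c1[O-].[K+] | intermediate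
7 | 2-(2-bromophenoxy)-3-methoxyaniline | COc1cccc(N)c1Oc1ccccc1Br | intermediate
8 | 4,6-dibromo-2-(2-bromophenoxy)-3-methoxyaniline | COc1c(Br)cc(Br)c(N)c1Oc1ccccc1Br | intermediate
9 | 4,6-dibromo-2-(2-bromophenoxy)-3-methoxybenzenediazonium bromide | COc1c(Br)cc(Br)c([N+]#N)c1Oc1ccccc1Br.[Br-] | intermediate
10 | 1,2,5-tribromo-3-(2-bromophenoxy)-4-methoxybenzene (CNP0117173.0; achiral) | COc1c(Br)cc(Br)c(Br)c1Oc1ccccc1Br | target

**Step count**
Total steps: 3. Longest linear sequence: 3 (1 → 4 → 7 → 10).

**Steps most likely to fail, with fallbacks**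

Step 2 (highest risk). The unprotected, electron-rich aminophenoxide may be N-arylated or oxidised by single-electron transfer, and the phenoxide is flanked on both sides. The fallback masks nitrogen as a nitro group. It sets out from 4: the potassium salt of 2-methoxy-6-nitrophenol F4 is arylated with 4 (KOtBu, MeCN, 70 °C) to give 2-(2-bromophenoxy)-1-methoxy-3-nitrobenzene F5. Reduction with Fe powder and NH4Cl in EtOH/H2O at 70 °C, which leaves the aryl bromide alone, returns to the route at 7.

Step 3. The diazonium or aryl radical next to the aryloxy group may close to a dibenzofuran (Pschorr), or ring B may take up bromine. The fallback gives up the amine logic and uses a free phenol as the director. It sets out from 4: 2-bromo-6-methoxyphenol F6 is arylated with 4 (KOtBu, THF, rt to 45 °C) to give 1-bromo-2-(2-bromophenoxy)-3-methoxybenzene F7. BBr3 in CH2Cl2 (−78 to 0 °C) cleaves the methyl ether to 3-bromo-2-(2-bromophenoxy)phenol F8. NBS (2.05 equiv) in MeCN at 0 °C brominates ortho and para to the free OH, which outruns ring B, to give 3,4,6-tribromo-2-(2-bromophenoxy)phenol F9. MeI with K2CO3 in acetone then returns to the route at 10. The methyl group must be off during this bromination, because ring B would react before the last position of a methylated ring A.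

Step 1 (lowest risk). Over-oxidation of 2, or a salt that oils out, would block the route. The fallback makes a symmetric salt by boron-to-iodine aryl transfer and so needs no dummy ligand. It sets out from 1: oxidation with NaBO3·4H2O in AcOH at 45 °C gives 1-bromo-2-(diacetoxyiodo)benzene F1. Treatment with (2-bromophenyl)boronic acid F2 and BF3·OEt2 in CH2Cl2 (−30 °C to rt), then aqueous NaBF4, gives bis(2-bromophenyl)iodonium tetrafluoroborate F3. F3 replaces 4 in step 2 and the route is rejoined at 7.

**Further compounds**
F1 | step 1 | 1-bromo-2-(diacetoxyiodo)benzene | CC(=O)OI(OC(C)=O)c1ccccc1Br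
F2 | step 1 | (2-bromophenyl)boronic acid | OB(O)c1ccccc1Br
F3 | step 1 | bis(2-bromophenyl)iodonium tetrafluoroborate | Brc1ccccc1[I+]c1ccccc1Br.F[B-](F)(F)F
F4 | step 2 | 2-methoxy-6-nitrophenol | COc1cccc([N+](=O)[O-])c1O
F5 | step 2 | 2-(2-bromophenoxy)-1-methoxy-3-nitrobenzene | COc1cccc([N+](=O)[O-])c1Oc1ccccc1Br
F6 | step 3 | 2-bromo-6-methoxyphenol | COc1cccc(Br)c1O
F7 | step 3 | 1-bromo-2-(2-bromophenoxy)-3-methoxybenzene | COc1cccc(Br)c1Oc1ccccc1Br
F8 | step 3 | 3-bromo-2-(2-bromophenoxy)phenol | Oc1cccc(Br)c1Oc1ccccc1Br
F9 | step 3 | 3,4,6-tribromo-2-(2-bromophenoxy)phenol | Oc1c(Br)cc(Br)c(Br)c1Oc1ccccc1Br
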